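**Plan**
- Retrosynthesis: the acid goes back to the C1 primary alcohol and the saturated ring to its C4=C5 alkene. Both ring C–O bonds (C3–O and C6–O) are then cut at once, because the C3–O–O–C6 bridge over the carbon run C3–C4(Me)–C5–C6(Me) of the 1,2-dioxane is the retron of O2 adding across a 1,3-diene.
- The diene, (3E,5E,8R)-4,6,8-trimethyl-17-phenylheptadeca-3,5-dien-1-ol, is cut at C2–C3 (oxirane), at C3=C4 and C5=C6 (two methylaluminations of terminal alkynes), at C4–C5 (ethynyl coupling), at C6–C7 (acetylide alkylation) and at C8–CH3 (enolate methylation of 11-phenylundecanoic acid).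
- Forward order: chain with C8 → alkyne → E-iodoalkene → enyne → E,E-dienol → dioxine (the only ring made; the phenyl ring is bought) → dioxane → acid.
- Stereochemistry: C8 from an Evans methylation. C3 and the quaternary C6 are set relative to each other by the diene geometry in the suprafacial cycloaddition. C4 comes from syn hydrogen delivery by diimide to the less hindered ring face.

Key step: step 9

Remark: nothing within reach of the diene can bias its two faces, so step 9 is planned to give the wanted (3S,6R) dioxine together with its (3R,6S) ring diastereomer (same 8R centre). The wanted one is carried on after chromatographic (HPLC) separation.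

**Route**

Step 1
Reactants: 1 11-phenylundecanoic acid; 2 (R)-4-benzyl-1,3-oxazolidin-2-one
Product: 4 (4R)-4-benzyl-3-(11-phenylundecanoyl)-1,3-oxazolidin-2-one, via mixed pivalic anhydride 3 (not isolated)
Conditions: PivCl, Et3N, THF, −20 °C; then 2, LiCl, rt
Reagents that add atoms: none
Why: Evans auxiliary attachment through the mixed anhydride; the hindered pivaloyl carbonyl is not attacked and LiCl lets Et3N activate the oxazolidinone N–H.

Step 2
Reactants: 4
Product: 6 (4R)-4-benzyl-3-[(2R)-2-methyl-11-phenylundecanoyl]-1,3-oxazolidin-2-one, via sodium Z-enolate 5 (not isolated)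
Conditions: NaN(SiMe3)2, THF, −78 °C; MeI, −78 → −40 °C; chromatography
Reagents that add atoms: iodomethane, CI
Why: Evans asymmetric alkylation, in which the chelated Z-enolate is methylated on the face away from the benzyl group, so the (R)-auxiliary should give the (R)-α-methyl centre (C8 of the target).

Step 3
Reactants: 6
Product: 7 (2R)-2-methyl-11-phenylundecan-1-ol
Conditions: LiBH4, Et2O, H2O (1 equiv), 0 °C
Reagents that add atoms: none
Why: reductive cleavage of the N-acyl oxazolidinone gives the primary alcohol without epimerising the α-centre and returns the auxiliary.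

Step 4
Reactants: 7
Product: 8 [(10R)-11-iodo-10-methylundecyl]benzene
Conditions: I2, PPh3, imidazole, CH2Cl2, 0 °C → rt
Reagents that add atoms: iodine, II
Why: Appel-type iodination of a primary alcohol; the stereocentre is one carbon away and is not touched.

Step 5
Reactants: 8
Product: 9 (4R)-4-methyl-13-phenyltridec-1-yne
Conditions: lithium acetylide–ethylenediamine complex, DMSO, 15 °C → rt
Reagents that add atoms: lithium acetylide–ethylenediamine complex, [Li+].[C-]#C.NCCN
Why: SN2 alkylation of lithium acetylide, a standard reaction of β-methyl-branched primary iodides in DMSO, adds C6 and C5.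

Step 6
Reactants: 9
Product: 11 [(10R,12E)-13-iodo-10,12-dimethyltridec-12-en-1-yl]benzene, via alkenyldimethylalane 10 (not isolated)
Conditions: AlMe3, Cp2ZrCl2 (cat.), CH2Cl2, rt; then I2, THF, −30 → 0 °C
Reagents that add atoms: trimethylaluminium, C[Al](C)C; iodine, II
Why: Negishi zirconium-catalysed carboalumination adds CH3 and Al syn across the terminal alkyne (methyl to C6, aluminium to C5), and iodinolysis with retention gives the E-iodoalkene.

Step 7
Reactants: 11
Product: 12 [(10R,12E)-10,12-dimethylpentadec-12-en-14-yn-1-yl]benzene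
Conditions: ethynylmagnesium bromide, ZnBr2, THF, 0 °C; then 11, Pd(PPh3)4 (cat.), rt
Reagents that add atoms: ethynylmagnesium bromide, C#C[Mg]Br
Why: Negishi coupling of the alkenyl iodide with ethynylzinc bromide under zerovalent palladium catalysis keeps the alkene geometry and gives the terminal enyne directly.

Step 8
Reactants: 12
Product: 15 (3E,5E,8R)-4,6,8-trimethyl-17-phenylheptadeca-3,5-dien-1-ol, via dienyldimethylalane 13 (not isolated), via lithium butyl(dienyl)dimethylalanate 14 (not isolated)
Conditions: AlMe3, Cp2ZrCl2 (cat.), CH2Cl2, rt; evaporate; n-BuLi, hexane/THF, −30 °C; oxirane, → rt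
Reagents that add atoms: trimethylaluminium, C[Al](C)C; oxirane, C1CO1
Why: a second syn carboalumination of the conjugated enyne sets the C3=C4 E-alkene with the C4 methyl, and the derived lithium alanate opens oxirane at the alkenyl carbon with retention to add C2 and C1.

Step 9
Reactants: 15
Product: 16 2-[(3S,6R)-4,6-dimethyl-6-[(2R)-2-methyl-11-phenylundecyl]-3,6-dihydro-1,2-dioxin-3-yl]ethan-1-ol
Conditions: O2, hν (visible), 5,10,15,20-tetraphenylporphyrin (cat.), CH2Cl2, −20 °C; HPLC separation of the ring diastereomer
Reagents that add atoms: dioxygen, O=O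
Why: Sensitised singlet oxygen adds across C3 and C6 of the s-cis rotamer of the 3,5-diene in a [4+2] cycloaddition (concerted, or through a short-lived perepoxide that closes on the same face), the closest known reaction type being the photooxygenation of acyclic 1,1,3-trisubstituted 1,3-dienes to 3,6-dihydro-1,2-dioxines. The six-membered peroxide ring is closed by cycloaddition, both C–O bonds (O–C3 and O–C6) forming in one event from one O2 molecule. C3 and the quaternary C6 are set relative to each other by the E,E geometry: suprafacial addition puts the two outside groups (CH2CH2OH on C3 and the CH2 of the side chain on C6) cis, with C3–H and the C6 methyl on the other face. The sense of the ring relative to the remote C8 centre is not controlled, so the (3S,6R) and (3R,6S) adducts should form together and the former is separated. The step needs [4+2] to win over the ene reaction at the allylic C–H bonds; the C4 methyl helps by destabilising the s-trans rotamer (A(1,3) strain with the C6 methyl), and a non-polar solvent at low temperature disfavours the polar ene channel.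

Step 10
Reactants: 16
Product: 17 2-[(3S,4S,6R)-4,6-dimethyl-6-[(2R)-2-methyl-11-phenylundecyl]-1,2-dioxan-3-yl]ethan-1-ol
Conditions: KO2CN=NCO2K (excess, in portions), AcOH, MeOH/CH2Cl2, 0 °C → rt
Reagents that add atoms: none
Why: diimide reduction transfers two hydrogens syn to C4=C5 without cleaving the O–O bond and should add on the face of C3–H and the C6 methyl, away from the two cis CH2 substituents, which places the C4 methyl cis to the C3 side chain (4S).

Step 11
Reactants: 17
Product: 19 2-[(3S,4S,6R)-4,6-dimethyl-6-[(2R)-2-methyl-11-phenylundecyl]-1,2-dioxan-3-yl]acetic acid, via dioxanylacetaldehyde 18 (not isolated)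
Conditions: TEMPO (cat.), PhI(OAc)2, MeCN/H2O, rt
Reagents that add atoms: water, O
Why: oxoammonium (TEMPO) oxidation of the primary alcohol through the aldehyde hydrate to the acid runs under mildly acidic, non-reducing conditions that a dialkyl peroxide tolerates and that avoid base-induced ring opening of the β-peroxy carbonyl compound.

**Compound list**
1 | 11-phenylundecanoic acid | OC(=O)CCCCCCCCCCc1ccccc1 | starting material
2 | (R)-4-benzyl-1,3-oxazolidin-2-one | O=C1OC[C@@H](Cc2ccccc2)N1 | starting material
3 | 11-phenylundecanoic pivalic anhydride | CC(C)(C)C(=O)OC(=O)CCCCCCCCCCc1ccccc1 | intermediate (not isolated)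
4 | (4R)-4-benzyl-3-(11-phenylundecanoyl)-1,3-oxazolidin-2-one | O=C(CCCCCCCCCCc1ccccc1)N1[C@H](Cc2ccccc2)COC1=O | intermediate
5 | sodium Z-enolate of 4 | [Na+].[O-]/C(=C\CCCCCCCCCc1ccccc1)N1[C@H](Cc2ccccc2)COC1=O | intermediate (not isolated)
6 | (4R)-4-benzyl-3-[(2R)-2-methyl-11-phenylundecanoyl]-1,3-oxazolidin-2-one | C[C@H](CCCCCCCCCc1ccccc1)C(=O)N1[C@H](Cc2ccccc2)COC1=O | intermediate
7 | (2R)-2-methyl-11-phenylundecan-1-ol | C[C@H](CCCCCCCCCc1ccccc1)CO | intermediate
8 | [(10R)-11-iodo-10-methylundecyl]benzene | C[C@H](CCCCCCCCCc1ccccc1)CI | intermediate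
9 | (4R)-4-methyl-13-phenyltridec-1-yne | C[C@H](CCCCCCCCCc1ccccc1)CC#C | intermediate
10 | dimethyl[(1E,4R)-2,4-dimethyl-13-phenyltridec-1-en-1-yl]alane | C[C@H](CCCCCCCCCc1ccccc1)C/C(C)=C/[Al](C)C | intermediate (not isolated)
11 | [(10R,12E)-13-iodo-10,12-dimethyltridec-12-en-1-yl]benzene | C[C@H](CCCCCCCCCc1ccccc1)C/C(C)=C/I | intermediate
12 | [(10R,12E)-10,12-dimethylpentadec-12-en-14-yn-1-yl]benzene | C[C@H](CCCCCCCCCc1ccccc1)C/C(C)=C/C#C | intermediate
13 | dimethyl[(1E,3E,6R)-2,4,6-trimethyl-15-phenylpentadeca-1,3-dien-1-yl]alane | C[C@H](CCCCCCCCCc1ccccc1)C/C(C)=C/C(C)=C/[Al](C)C | intermediate (not isolated)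
14 | lithium butyl(dimethyl)[(1E,3E,6R)-2,4,6-trimethyl-15-phenylpentadeca-1,3-dien-1-yl]alanate | [Li+].CCCC[Al-](C)(C)/C=C(C)/C=C(C)/C[C@H](C)CCCCCCCCCc1ccccc1 | intermediate (not isolated)
15 | (3E,5E,8R)-4,6,8-trimethyl-17-phenylheptadeca-3,5-dien-1-ol | C[C@H](CCCCCCCCCc1ccccc1)C/C(C)=C/C(C)=C/CCO | intermediate
16 | 2-[(3S,6R)-4,6-dimethyl-6-[(2R)-2-methyl-11-phenylundecyl]-3,6-dihydro-1,2-dioxin-3-yl]ethan-1-ol | C[C@H](CCCCCCCCCc1ccccc1)C[C@]1(C)C=C(C)[C@H](CCO)OO1 | intermediate
17 | 2-[(3S,4S,6R)-4,6-dimethyl-6-[(2R)-2-methyl-11-phenylundecyl]-1,2-dioxan-3-yl]ethan-1-ol | C[C@H](CCCCCCCCCc1ccccc1)C[C@]1(C)C[C@H](C)[C@H](CCO)OO1 | intermediate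
18 | 2-[(3S,4S,6R)-4,6-dimethyl-6-[(2R)-2-methyl-11-phenylundecyl]-1,2-dioxan-3-yl]acetaldehyde | C[C@H](CCCCCCCCCc1ccccc1)C[C@]1(C)C[C@H](C)[C@H](CC=O)OO1 | intermediate (not isolated)
19 | 2-[(3S,4S,6R)-4,6-dimethyl-6-[(2R)-2-methyl-11-phenylundecyl]-1,2-dioxan-3-yl]acetic acid | C[C@H](CCCCCCCCCc1ccccc1)C[C@]1(C)C[C@H](C)[C@H](CC(=O)O)OO1 | target

**Step count**
Total steps: 11. Longest linear sequence: 11.

**Steps most likely to fail**

1. Step 9. The cycloaddition has no facial bias from C8, so the two ring diastereomers should form in similar amounts and may co-elute; the ene reaction at the trisubstituted alkenes may also take part of the material. Fallback, resolution through a covalently bound chiral acid, setting out from 16 (unseparated) and coming back at 17: the mixture is taken through step 10, which gives 17 together with 2-[(3R,4R,6S)-4,6-dimethyl-6-[(2R)-2-methyl-11-phenylundecyl]-1,2-dioxan-3-yl]ethan-1-ol F1. Esterification with (S)-2-methoxy-2-phenylacetic acid (DCC, DMAP, CH2Cl2) should give the (S)-2-methoxy-2-phenylacetate of 17 F2 and the (S)-2-methoxy-2-phenylacetate of the diastereomer F3, which differ near the new ester centre and are separated by chromatography or crystallisation. K2CO3 in MeOH at rt then cleaves F2 back to 17, which enters step 11.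

2. Step 10. Diimide transfers hydrogen slowly to a trisubstituted alkene, and the facial preference at C4 may be modest because the ring can place both the C3 side chain and the C6 methyl pseudo-axial. Fallback, a stepwise radical hydrogenation in place of the concerted transfer, setting out from 16 and coming back at 17: hydrogen-atom-transfer hydrogenation with Mn(dpm)3 (cat.), PhSiH3 and t-BuOOH in i-PrOH at rt. A hydrogen atom should add to C5 and the tertiary C4 radical should take its hydrogen axially, anti to the pseudo-axial C3 side chain, which again places the C4 methyl cis to it. The in-ring radical is poorly aligned with the O–O bond, so attack on the peroxide should be slow. No new compound is formed on the way (none F0).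

3. Step 8. Carboalumination of the conjugated enyne may be incomplete or unselective, and the dienylalanate may open oxirane sluggishly. Fallback, a convergent alkenyl–alkenyl coupling, setting out from 9 (through alane 10 of step 6) and coming back at 15, so that the iodination of step 6 and steps 7 and 8 are bypassed: pent-3-yn-1-ol is silylated (TBSCl, imidazole) to tert-butyl(dimethyl)(pent-3-yn-1-yloxy)silane F4. Hydrozirconation with excess Cp2Zr(H)Cl at 50 °C, so that zirconium settles on the methyl-bearing alkyne carbon, gives the alkenylzirconocene chloride F5, and iodine converts it to tert-butyl{[(3E)-4-iodopent-3-en-1-yl]oxy}dimethylsilane F6. Alane 10 is then coupled directly with F6 (Pd(PPh3)4, ZnCl2, THF; Negishi coupling under zerovalent palladium catalysis with retention at both alkenes) to the tert-butyldimethylsilyl ether of 15 F7, and Bu4NF in THF returns 15.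

**Further compounds**
F1 | step 9 | 2-[(3R,4R,6S)-4,6-dimethyl-6-[(2R)-2-methyl-11-phenylundecyl]-1,2-dioxan-3-yl]ethan-1-ol | C[C@H](CCCCCCCCCc1ccccc1)C[C@@]1(C)C[C@@H](C)[C@@H](CCO)OO1
F2 | step 9 | 2-[(3S,4S,6R)-4,6-dimethyl-6-[(2R)-2-methyl-11-phenylundecyl]-1,2-dioxan-3-yl]ethyl (2S)-2-methoxy-2-phenylacetate | C[C@H](CCCCCCCCCc1ccccc1)C[C@]1(C)C[C@H](C)[C@H](CCOC(=O)[C@@H](OC)c2ccccc2)OO1
F3 | step 9 | 2-[(3R,4R,6S)-4,6-dimethyl-6-[(2R)-2-methyl-11-phenylundecyl]-1,2-dioxan-3-yl]ethyl (2S)-2-methoxy-2-phenylacetate | C[C@H](CCCCCCCCCc1ccccc1)C[C@@]1(C)C[C@@H](C)[C@@H](CCOC(=O)[C@@H](OC)c2ccccc2)OO1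
F0 | step 10 | none | none
F4 | step 8 | tert-butyl(dimethyl)(pent-3-yn-1-yloxy)silane | CC#CCCO[Si](C)(C)C(C)(C)C
F5 | step 8 | chloro{(2E)-5-[tert-butyl(dimethyl)silyloxy]pent-2-en-2-yl}zirconocene | Cl[Zr](C1C=CC=C1)(C1C=CC=C1)/C(C)=C/CCO[Si](C)(C)C(C)(C)C
F6 | step 8 | tert-butyl{[(3E)-4-iodopent-3-en-1-yl]oxy}dimethylsilane | C/C(I)=C\CCO[Si](C)(C)C(C)(C)C
F7 | step 8 | tert-butyl(dimethyl){[(3E,5E,8R)-4,6,8-trimethyl-17-phenylheptadeca-3,5-dien-1-yl]oxy}silane | C[C@H](CCCCCCCCCc1ccccc1)C/C(C)=C/C(C)=C/CCO[Si](C)(C)C(C)(C)C
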